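The pyran ring (ring C) of this (2S)-flavan is cut at both of its bonds to ring A, O1–C8a and C4–C4a. Ring A then becomes 3,5-dimethoxy-4-prenylbenzyne, and ring B with C2–C4 becomes the lithium alkoxide of (S)-3-chloro-1-(4-methoxyphenyl)propan-1-ol, whose stereocentre is set by a CBS reduction. In one operation the alkoxide adds to the aryne at C8a, as dictated by the C5 methoxy group beside the triple bond, and the C4a aryllithium so formed closes ring C by displacing chloride at C4. The aryne is released from a symmetric aryl chloride, so only one aryne can arise.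

Key step: step 3

Remark: chromane numbering is used throughout (O1, C2, C3, C4, C4a, C5 to C8, C8a); compounds 1, 2 and 5 are taken as commercially available.

Step 1
Reactants: 1 1-chloro-3,5-dimethoxybenzene; 2 prenyl bromide (1-bromo-3-methylbut-2-ene)
Product: 4 5-chloro-1,3-dimethoxy-2-(3-methylbut-2-en-1-yl)benzene, via aryllithium 3 (not isolated)
Conditions: n-BuLi, THF, −78 → 0 °C; then 2, −78 °C → rt
Reagents that add atoms: none
Why: Cooperative directed ortho-metalation by the two methoxy groups should lithiate the carbon between them (para to chlorine, so 3 cannot lose LiCl), and the aryllithium should then displace bromide at the primary carbon of 2 (SN2 allylation).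

Step 2
Reactants: 5 3-chloro-1-(4-methoxyphenyl)propan-1-one
Product: 6 (S)-3-chloro-1-(4-methoxyphenyl)propan-1-ol
Conditions: (R)-2-methyl-CBS-oxazaborolidine (10 mol %), BH3·SMe2, THF, −20 °C; then MeOH, aq. NH4Cl
Reagents that add atoms: none
Why: In this CBS reduction the catalyst–borane complex binds the ketone with the aryl group away from the B-methyl group, so hydride should be delivered to the Re face and give the S alcohol (aryl outranks CH2CH2Cl, as in the acetophenone model).

Step 3
Reactants: 4 5-chloro-1,3-dimethoxy-2-(3-methylbut-2-en-1-yl)benzene; 6 (S)-3-chloro-1-(4-methoxyphenyl)propan-1-ol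
Product: 11 (2S)-5,7-dimethoxy-2-(4-methoxyphenyl)-6-(3-methylbut-2-en-1-yl)chromane, via lithium alkoxide 7 (not isolated), via chloroaryllithium 8 (not isolated), via aryne 9 (not isolated), via ring-open aryllithium 10 (not isolated)
Conditions: 6 (1.5 equiv), n-BuLi, THF, −78 °C; then 4; LiTMP (from 2,2,6,6-tetramethylpiperidine and n-BuLi) added slowly, −20 °C → 23 °C
Reagents that add atoms: none
Why: Proposed new method: LiTMP should remove the proton of 4 between chlorine and methoxy to give 8, which loses LiCl to aryne 9; alkoxide 7 adds to the aryne carbon remote from the C5 methoxy group (the future C8a), which places the carbanion of 10 on the future C4a, and this aryllithium then displaces chloride from the CH2Cl carbon to form the C4–C4a bond. The closest known reaction types are the addition of alkali alkoxides to arynes made from haloarenes with base, the aryne annulation in which a heteroatom nucleophile adds and the resulting aryl anion attacks a tethered electrophile (xanthones from ortho-hydroxybenzoates), and the Parham cyclialkylation of ortho-lithiated aryl 3-halopropyl ethers to chromans; their merger with a 3-chloroalkoxide as combined O-nucleophile and C-electrophile is the part not yet shown. Ring C closes in the 6-exo-tet mode (aryl carbanion on a primary alkyl chloride, leaving group outside the ring). No stereocentre is formed: C2 comes from 6 and none of its bonds is broken, so the S configuration is kept. The step needs regioselective O-addition, which the methoxy group beside the triple bond secures (inductive stabilisation and lithium chelation of the adjacent carbanion, attack at the more open aryne carbon), and because 4 is symmetric only one aryne can form; it also needs 7 to outrun LiTMP and 8 as nucleophiles (excess 7, slow addition of base) and 10 to stay unprotonated (alcohol fully deprotonated beforehand, aprotic medium).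

Compound list
1 | 1-chloro-3,5-dimethoxybenzene | COc1cc(Cl)cc(OC)c1 | starting material
2 | prenyl bromide (1-bromo-3-methylbut-2-ene) | CC(C)=CCBr | starting material
3 | (4-chloro-2,6-dimethoxyphenyl)lithium | COc1cc(Cl)cc(OC)c1[Li] | intermediate
4 | 5-chloro-1,3-dimethoxy-2-(3-methylbut-2-en-1-yl)benzene | COc1cc(Cl)cc(OC)c1CC=C(C)C | intermediate
5 | 3-chloro-1-(4-methoxyphenyl)propan-1-one | COc1ccc(C(=O)CCCl)cc1 | starting material
6 | (S)-3-chloro-1-(4-methoxyphenyl)propan-1-ol | COc1ccc([C@@H](O)CCCl)cc1 | intermediate
7 | lithium (S)-3-chloro-1-(4-methoxyphenyl)propan-1-olate | COc1ccc([C@@H](O[Li])CCCl)cc1 | intermediate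
8 | [6-chloro-2,4-dimethoxy-3-(3-methylbut-2-en-1-yl)phenyl]lithium | COc1cc(Cl)c([Li])c(OC)c1CC=C(C)C | intermediate
9 | 1,2-didehydro-3,5-dimethoxy-4-(3-methylbut-2-en-1-yl)benzene (aryne) | COC1=C(CC=C(C)C)C(OC)=CC#C1 | intermediate
10 | [6-{[(1S)-3-chloro-1-(4-methoxyphenyl)propyl]oxy}-2,4-dimethoxy-3-(3-methylbut-2-en-1-yl)phenyl]lithium | COc1ccc([C@H](CCCl)Oc2cc(OC)c(CC=C(C)C)c(OC)c2[Li])cc1 | intermediate
11 | (2S)-5,7-dimethoxy-2-(4-methoxyphenyl)-6-(3-methylbut-2-en-1-yl)chromane | COc1ccc([C@@H]2CCc3c(cc(OC)c(CC=C(C)C)c3OC)O2)cc1 | target

Total step count: 3. Longest linear sequence: 2 steps (step 1 then step 3, or step 2 then step 3).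

Steps most likely to fail

Step 3 (Proposed new method). The lithium alkoxide may lose the competition for the aryne to LiTMP or to chloroaryllithium 8, which would give amine or biaryl adducts. The ring-open aryllithium may also be protonated, or may eliminate HCl from the side chain, before it alkylates. The fallback uses known chemistry, sets out from 6 and 4 and returns at 11. Alcohol 6 is closed with KOtBu in THF (Williamson 4-exo-tet closure, stereocentre untouched) to (S)-2-(4-methoxyphenyl)oxetane F1. Chloride 4 is lithiated with LiTMP at −78 °C to 8 and held at that temperature so that LiCl is not lost; with BF3·OEt2 this aryllithium should open F1 at its CH2–O carbon and give, after work-up, (S)-3-[6-chloro-2,4-dimethoxy-3-(3-methylbut-2-en-1-yl)phenyl]-1-(4-methoxyphenyl)propan-1-ol F2. Intramolecular C–O coupling of F2 (Pd(OAc)2, 2-di-tert-butylphosphino-2',4',6'-triisopropylbiphenyl, Cs2CO3, toluene, 90 °C) should then close ring C to 11 with retention at C2.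

Step 1. Metalation may occur beside chlorine instead of between the methoxy groups, after which LiCl is lost and aryne-derived products form; allylation of the hindered aryllithium may also be slow. The fallback avoids metalation of a chlorinated ring, sets out from 2 and returns at 4. 1,3-Dimethoxybenzene F3 (purchased) is treated with n-BuLi and then 2 (directed ortho-metalation between the methoxy groups, then allylation) to give 1,3-dimethoxy-2-(3-methylbut-2-en-1-yl)benzene F4. Sterically controlled C–H borylation ([Ir(cod)OMe]2, 4,4'-di-tert-butyl-2,2'-bipyridine, B2pin2, THF, 80 °C) should take place at the only ring CH without an ortho substituent and give 2-[3,5-dimethoxy-4-(3-methylbut-2-en-1-yl)phenyl]-4,4,5,5-tetramethyl-1,3,2-dioxaborolane F5. CuCl2 in MeOH/H2O at 80 °C should then replace boron by chlorine to give 4.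

Step 2. Facial selectivity of hydride delivery may be incomplete, because the electron-rich aryl ketone binds the catalyst weakly and uncatalysed borane reduction competes. The fallback is a resolution, sets out from 5 and returns at 6. NaBH4 in MeOH reduces 5 to racemic 3-chloro-1-(4-methoxyphenyl)propan-1-ol F6. Immobilised Candida antarctica lipase B with vinyl acetate in toluene at rt should acetylate the R enantiomer selectively to (R)-3-chloro-1-(4-methoxyphenyl)propyl acetate F7, which leaves the S alcohol 6 to be separated by chromatography.

Further compounds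
F1 | step 3 | (S)-2-(4-methoxyphenyl)oxetane | COc1ccc([C@@H]2CCO2)cc1
F2 | step 3 | (S)-3-[6-chloro-2,4-dimethoxy-3-(3-methylbut-2-en-1-yl)phenyl]-1-(4-methoxyphenyl)propan-1-ol | COc1ccc([C@@H](O)CCc2c(Cl)cc(OC)c(CC=C(C)C)c2OC)cc1
F3 | step 1 | 1,3-dimethoxybenzene (purchased) | COc1cccc(OC)c1
F4 | step 1 | 1,3-dimethoxy-2-(3-methylbut-2-en-1-yl)benzene | COc1cccc(OC)c1CC=C(C)C
F5 | step 1 | 2-[3,5-dimethoxy-4-(3-methylbut-2-en-1-yl)phenyl]-4,4,5,5-tetramethyl-1,3,2-dioxaborolane | COc1cc(B2OC(C)(C)C(C)(C)O2)cc(OC)c1CC=C(C)C
F6 | step 2 | rac-3-chloro-1-(4-methoxyphenyl)propan-1-ol | COc1ccc(C(O)CCCl)cc1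
F7 | step 2 | (R)-3-chloro-1-(4-methoxyphenyl)propyl acetate | COc1ccc([C@H](OC(C)=O)CCCl)cc1
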